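Take the side product as a ledger of the partner, since you asked for a quick number and this one can be reckoned quickly.

| flask | starting material | partner | second substrate | remark | time |
|---|---|---|---|---|---|
| autumn | 0.020 M | 1.2 equiv | 0.50 equiv | run made earlier |  |
| summer | 0.020 M | 1.2 equiv | 0.25 equiv | run made earlier |  |
| midnight | 0.020 M | 1.2 equiv | 0.38 equiv | run made earlier |  |
| Friday's | 0.020 M (fed, over 15 h) | 1.20 equiv | 0.500 equiv | all else is in the flask from the start; the feed brings no volume worth counting | 20 h |
| Tuesday's | 0.020 M | 1.20 equiv | 0.500 equiv (fed, over 15 h) | all else is in the flask from the start; the feed brings no volume worth counting | 20 h |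
| Monday's | 0.020 M | 1.20 equiv | 0.500 equiv | everything together at the start | 20 h |

| run | time / h | side product / % | target / % | starting material / % |
|---|---|---|---|---|
| autumn | 1.00 | 4 | 11 | 87 |
| autumn | 3.00 | 13 | 18 | 68 |
| autumn | 6.00 | 32 | 16 | 54 |
| autumn | 8.00 | 42 | 13 | 48 |
| autumn | 12.0 | 48 | 9 | 43 |
| summer | 1.00 | 2 | 11 | 85 |
| summer | 2.00 | 8 | 16 | 73 |
| summer | 3.00 | 15 | 17 | 67 |
| summer | 6.00 | 32 | 16 | 51 |
| summer | 12.0 | 52 | 10 | 40 |
| midnight | 1.00 | 5 | 11 | 86 |
| midnight | 3.00 | 15 | 16 | 65 |
| midnight | 6.00 | 31 | 13 | 54 |
| midnight | 8.00 | 38 | 12 | 46 |
| midnight | 12.0 | 49 | 10 | 41 |

(standard deviation of a reading: 1.5 percentage points)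

- in percentages every species weighs as the starting material in it: one side product counts as two

* the flask that comes out highest in amount of side product, in percent of the starting material charged; "all alike" if 1.5 percentage points covers them all (Friday's / Tuesday's / Monday's / all alike)
* amount of side product at the end, in percent of the starting material charged, Friday's
* amount of side product at the end, in percent of the starting material charged, Tuesday's
* amount of side product at the end, in percent of the starting material charged, Monday's

The percentages close near 100 and one side product counts as two, so target ever made is the target standing plus half the side product. The summer run at 12.0 h gives 30.0% for the partner yield, the share of the charged partner that has become target, target since lost included. The autumn run, with twice the second substrate, gives 27.5%, which is less, but the gap is 3 percentage points of target against a scatter of 1.5 points per reading, so I read it as a hint. In the autumn run target made reads 34.0% at 8.00 h and 33.0% at 12.0 h, so I stop counting there.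

Side product at the end is then twice the difference between target made and target left, and I run target left forward from its last two readings. Monday's, on the autumn yield, comes to 57.4%. Tuesday's has been fed 0.100 of second substrate by 3.00 h, less than the summer run's 0.25 equiv, so I give it the summer yield and 61.3%. Friday's feed has delivered on average 26.7% of its charge over the first 8.00 h, the time from which target made in the autumn run reads flat; scaling target made by that and counting no target left gives 17.6%.

Your forecast reads 25% for Friday's, 66% for Tuesday's and 67% for Monday's, with Monday's highest, on the ground that “the second substrate has no visible kinetic effect at 0.25–0.50 equiv”. We differ there: I put Tuesday's above Monday's by 3.9 points.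

The flask gives 19.6% for Friday's, 64.3% for Tuesday's and 59.2% for Monday's, so Tuesday's stands highest. At 20.0 h, c(second product) in Tuesday's is 0.00183 M, less than the 0.00476 M in Monday's. Put to Tuesday's with its target of 5.00%, the partner yield gives 62.0%.

    starting material + target → side product (k = 14.0 /M/h)
    partner → decomposed reagent (k = 0.217 /h)
    starting material + partner → target (k = 7.67 /M/h)
    2 second substrate → homo dimer (k = 48.0 /M/h)
    second substrate + partner → second product (k = 27.9 /M/h)

Leave Tuesday's flask until 2.0 d and count no target left, and the partner yield gives side product of 72.0%; computed, it is 73.2%, with target at 0.574% and the partner, the limiting reagent, at 0% of its charge.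

The readings are calculated for substances that don't exist; the scatter is artificial.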